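**Assumption:** the target has no stereocentres, so "single enantiomer" is read as the single (Z)-alkene isomer; that geometry is the only stereochemical element to control.

## Retrosynthetic overview
1. The target is the mono-O-demethyl derivative of a symmetric tetramethyl ether, (Z)-ArC7–CH=CH–C7Ar with Ar = 3,5-dimethoxyphenyl. All four OMe groups are equivalent, so removing any one gives the target.
2. The symmetric (Z)-alkene is disconnected at C8=C9 by Z-selective homometathesis of a single terminal alkene, Ar(CH2)7CH=CH2.
3. That alkene is disconnected at the benzylic C–C bond: 3,5-dimethoxybenzyl bromide plus oct-7-enyl Grignard (Cu-catalysed sp3–sp3 coupling).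
4. No rings are formed; both arenes are purchased intact.

## Route

**Step 1**
Reactants: **1** 8-bromooct-1-ene; **2** 3,5-dimethoxybenzyl bromide
Product: **3** 1,3-dimethoxy-5-(non-8-en-1-yl)benzene
Conditions: (i) **1** (1.3 equiv), Mg, cat. I2, THF, rt→40 °C; (ii) add to **2** with Li2CuCl4 (5 mol%), THF, −10 °C→rt; aq. NH4Cl workup
Reagents that add atoms: none (both coupling partners are the numbered reactants)
Why: Kochi-type Cu-catalysed Grignard/benzyl bromide cross-coupling forms the ArCH2–CH2 bond; the terminal alkene and aryl methyl ethers are inert, and no stereocentre is formed.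

**Step 2**
Reactants: **3** (2 molecules)
Product: **4** (Z)-1,16-bis(3,5-dimethoxyphenyl)hexadec-8-ene
Conditions: Grubbs Z-selective cyclometalated Ru catalyst (N-adamantyl-chelated NHC, nitrato ligand; 1–2 mol%), THF (~3 M), 35 °C, static vacuum to remove ethylene
Reagents that add atoms: none (ethylene is lost)
Why: Z-selective olefin homometathesis of an unhindered terminal alkene; the chelated catalyst forces a syn metallacyclobutane and typically gives ≥95% Z, and the remote aryl ethers do not interfere.

**Step 3**
Reactants: **4**
Product: **5** Oncostemonol E, 3-[(8Z)-16-(3,5-dimethoxyphenyl)hexadec-8-en-1-yl]-5-methoxyphenol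
Conditions: NaSEt (~1.1 equiv), degassed DMF, 130 °C, Ar, dark; stop at maximum mono-phenol by HPLC; aq. NH4Cl; chromatography
Reagents that add atoms: none (one CH3 is removed as EtSMe; H comes from workup)
Why: Thiolate SN2 O-demethylation (Feutrill–Mirrington). The phenoxide formed shuts down a second demethylation on the same ring, and because the four OMe groups are equivalent every mono-demethylation gives **5**. The outcome is statistical between the two rings, with a ceiling of about 50% **5**; recovered **4** is recycled, and the bis-phenol by-product can be remethylated (MeI/K2CO3) back to **4**. The isolated Z-alkene is untouched by thiolate when O2 and light are excluded.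

## Compound list
1 | 8-bromooct-1-ene | C=CCCCCCCBr | starting material
2 | 3,5-dimethoxybenzyl bromide | COc1cc(CBr)cc(OC)c1 | starting material
3 | 1,3-dimethoxy-5-(non-8-en-1-yl)benzene | COc1cc(CCCCCCCC=C)cc(OC)c1 | intermediate
4 | (Z)-1,16-bis(3,5-dimethoxyphenyl)hexadec-8-ene | COc1cc(OC)cc(CCCCCCC/C=C\CCCCCCCc2cc(OC)cc(OC)c2)c1 | intermediate
5 | Oncostemonol E, 3-[(8Z)-16-(3,5-dimethoxyphenyl)hexadec-8-en-1-yl]-5-methoxyphenol | COc1cc(O)cc(CCCCCCC/C=C\CCCCCCCc2cc(OC)cc(OC)c2)c1 | target

## Summary
Total steps: 3. Longest linear sequence: 3.

Steps most likely to fail (the route has only three, ranked by risk), each with a fallback that changes the approach: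

1. **Step 3** – statistical mono-demethylation (over-demethylation on the second ring; thiyl-radical Z→E erosion if O2 is present). Fallback: desymmetrise before joining the halves. Mono-demethylate **3** (one ring, so clean mono), protect the phenol as its TBS ether, run a Z-selective cross-metathesis with excess **3**, then remove TBS with TBAF.
2. **Step 2** – Z-selective homometathesis (incomplete conversion or lower Z purity). Fallback: an alkyne route. Alkylate acetylene twice with 1-(7-bromoheptyl)-3,5-dimethoxybenzene to give the symmetric internal alkyne, then Lindlar semi-hydrogenation to the (Z)-alkene. A salt-free Z-Wittig between Ar(CH2)7CHO and the ylide from Ar(CH2)8PPh3Br is a second option.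
3. **Step 1** – Cu-catalysed coupling (benzyl homocoupling to the bibenzyl, Wurtz products). Fallback: reverse the polarity with an sp2–sp3 Negishi coupling of 1-bromo-3,5-dimethoxybenzene with non-8-enylzinc bromide (from 9-bromonon-1-ene) using Pd/SPhos.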